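**Retrosynthetic overview**
- Target ⇒ (alkyne hydration, desilylation) 9‑ethynyl‑9‑silyloxy spiro‑enone ⇒ intramolecular aldol condensation (C7=C8) of a 1,4‑diketone carried on a finished oxolane; the cyclopentenone is the second and last ring.
- 1,4‑Diketone ⇒ (oxidation) triol ⇒ oxolane (first ring) by 5‑exo opening of a trisubstituted epoxide by the tertiary alcohol (inversion sets the spiro carbon); epoxide from asymmetric epoxidation of an (E)‑alkene.
- Alkene ⇒ B‑alkyl Suzuki union of a phytol‑derived C20 iodide (tertiary C–O centre from Sharpless epoxidation of natural phytol) with a C9 bromodiol.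
- Bromodiol ⇒ ethyl (S)‑lactate (its centre steers a chelation‑controlled ethynyl addition that sets the carbinol carbon and is later oxidised away) + (E)‑1‑iodobut‑1‑ene from but‑1‑yne.

Assumption: the SMILES is taken literally, i.e. (2S,5R,9S) in the 1‑oxaspiro[4.4]non‑7‑en‑6‑one core with a (4R,8R) side chain; C2 is then the mirror image of C2 of natural α‑tocopherol, so it is built from phytol with L‑(+)‑tartrate.

**Step 1**
Reactants: 1 (2E,7R,11R)-phytol
Product: 2 (2S,3S)-2,3-epoxyphytol
Conditions: Ti(OiPr)4 (10 mol %), L-(+)-diethyl tartrate (12 mol %), t-BuOOH, 4 Å MS, CH2Cl2, −20 °C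
Reagents that add atoms: tert-butyl hydroperoxide, CC(C)(C)OO
Why: Sharpless asymmetric epoxidation of the (E)-allylic alcohol; L-(+)-tartrate gives, as with geraniol, the (2S,3S)-epoxide, which fixes the quaternary C–O centre (later oxolane C2) as (S).

**Step 2**
Reactants: 2 (2S,3S)-2,3-epoxyphytol
Product: 3 (3S,7R,11R)-3,7,11,15-tetramethylhexadecane-1,3-diol
Conditions: NaAlH2(OCH2CH2OMe)2, THF, 0 °C to rt; aq. NaOH work-up
Reagents that add atoms: none
Why: Hydroxyl-directed hydride opening of the 2,3-epoxy alcohol (Red-Al reduction) occurs at C2 and leaves the tertiary C3–O bond untouched, so the 1,3-diol forms with retention at the stereocentre.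

**Step 3**
Reactants: 3 (3S,7R,11R)-3,7,11,15-tetramethylhexadecane-1,3-diol
Product: 4 (3S,7R,11R)-1-iodo-3,7,11,15-tetramethylhexadecan-3-ol
Conditions: I2, PPh3, imidazole, CH2Cl2, 0 °C
Reagents that add atoms: iodine, [I][I]
Why: Appel-type iodination converts only the primary alcohol, because the hindered tertiary alcohol does not form the oxyphosphonium leaving group.

**Step 4**
Reactants: 4 (3S,7R,11R)-1-iodo-3,7,11,15-tetramethylhexadecan-3-ol
Product: 5 triethylsilyl ether of 4
Conditions: TESOTf, 2,6-lutidine, CH2Cl2, −78 to 0 °C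
Reagents that add atoms: triethylsilyl trifluoromethanesulfonate, CC[Si](CC)(CC)OS(=O)(=O)C(F)(F)F
Why: Silyl triflate silylation masks the tertiary alcohol so that the iodine–lithium exchange of step 10 is possible.

**Step 5**
Reactants: 6 but-1-yne
Product: 8 (E)-1-iodobut-1-ene, via (E)-but-1-enylzirconocene chloride 7 (not isolated)
Conditions: Cp2Zr(H)Cl, THF, rt; then I2, 0 °C
Reagents that add atoms: iodine, [I][I]
Why: Schwartz hydrozirconation adds Zr–H syn and anti-Markovnikov to the terminal alkyne and iodinolysis goes with retention, giving only the (E)-vinyl iodide.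

**Step 6**
Reactants: 9 ethyl (S)-lactate
Product: 10 (2S)-2-hydroxy-N-methoxy-N-methylpropanamide
Conditions: MeNH(OMe)·HCl, i-PrMgCl, THF, −20 to 0 °C
Reagents that add atoms: N,O-dimethylhydroxylamine hydrochloride, CNOC.Cl
Why: Weinreb amide formation through the chloromagnesium amide works on the unprotected lactate (as in the preparation of lactate-derived ethyl ketones), and the magnesium alkoxide protects the (S) centre from enolisation.

**Step 7**
Reactants: 8 (E)-1-iodobut-1-ene; 10 (2S)-2-hydroxy-N-methoxy-N-methylpropanamide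
Product: 12 (2S,4E)-2-hydroxyhept-4-en-3-one, via (E)-but-1-enyllithium 11 (not isolated)
Conditions: 8, t-BuLi (2 equiv), Et2O, −78 °C; then 10 (0.4 equiv), −78 to 0 °C; aq. NH4Cl
Reagents that add atoms: none
Why: Weinreb ketone synthesis: iodine–lithium exchange gives the configurationally stable (E)-vinyllithium, one equivalent removes the hydroxyl proton and a second adds once to the amide through the stable chelated tetrahedral intermediate, so the (E)-enone forms without over-addition or racemisation.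

**Step 8**
Reactants: 12 (2S,4E)-2-hydroxyhept-4-en-3-one
Product: 14 (2S,4Z)-4-bromo-2-hydroxyhept-4-en-3-one, via anti-dibromide 13 (not isolated)
Conditions: Br2, CH2Cl2, −78 to 0 °C; then Et3N, 0 °C to rt
Reagents that add atoms: bromine, BrBr
Why: Bromination–dehydrobromination of the enone (E1cB loss of HBr from the α-carbon) gives the α-bromoenone as the more stable (Z) isomer with ethyl trans to the acyl group.

**Step 9**
Reactants: 14 (2S,4Z)-4-bromo-2-hydroxyhept-4-en-3-one
Product: 15 (2S,3S,4Z)-4-bromo-3-ethynylhept-4-ene-2,3-diol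
Conditions: HC≡CMgBr (3 equiv), CH2Cl2/THF, −78 to −20 °C; aq. NH4Cl
Reagents that add atoms: ethynylmagnesium bromide, C#C[Mg]Br
Why: Cram-chelate-controlled Grignard 1,2-addition: the magnesium alkoxide and the ketone oxygen form a five-membered chelate and the acetylide attacks the face opposite the methyl group, setting the tertiary carbinol centre (3S) that becomes C9 of the target.

**Step 10**
Reactants: 5 triethylsilyl ether of 4; 15 (2S,3S,4Z)-4-bromo-3-ethynylhept-4-ene-2,3-diol
Product: 18 (2S,3R,4E)-3-ethynyl-4-{(3S,7R,11R)-3,7,11,15-tetramethyl-3-[(triethylsilyl)oxy]hexadecyl}hept-4-ene-2,3-diol, via primary alkyllithium 16 (not isolated), via lithium alkyl(methoxy)borate 17 (not isolated)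
Conditions: 5 (1.5 equiv), t-BuLi, Et2O, −78 °C; B-methoxy-9-BBN, THF, −78 °C to rt; then 15, Pd(dppf)Cl2 (5 mol %), AsPh3, aq. K3PO4, DMF, rt to 45 °C
Reagents that add atoms: none
Why: B-alkyl Suzuki–Miyaura cross-coupling (iodine–lithium exchange, borate formation, Pd-catalysed coupling) joins the two fragments with retention of the alkene geometry, tolerates the free hydroxyls and touches no stereocentre.

**Step 11**
Reactants: 18 coupled (E)-alkene diol
Product: 21 (2S,3S)-3-{(2S,5S)-2-[(1S)-1-hydroxypropyl]-5-methyl-5-[(4R,8R)-4,8,12-trimethyltridecyl]oxolan-2-yl}pent-4-yne-2,3-diol, via silyl-protected epoxide 19 (not isolated), via desilylated epoxy alcohol 20 (not isolated)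
Conditions: 1,2:4,5-di-O-isopropylidene-β-L-erythro-2,3-hexodiulo-2,6-pyranose (enantiomer of the D-fructose-derived Shi ketone, 0.3 equiv), Oxone (2KHSO5·KHSO4·K2SO4), K2CO3, Bu4NHSO4, MeCN/CH2(OMe)2/aq. Na2B4O7 buffer, 0 °C; then CSA, MeOH/CH2Cl2, 0 °C to rt
Reagents that add atoms: potassium peroxymonosulfate (Oxone), [K+].[O-]S(=O)(=O)OO
Why: Shi asymmetric epoxidation with the L-series ketone (the D-fructose-derived ketone would attack the opposite face; the chosen face is also the one favoured by A(1,2) strain next to the allylic carbinol) followed by acid-induced desilylation and 5-exo-tet opening of the epoxide by the tertiary hydroxyl with inversion closes the oxolane and sets the future spiro centre, while the CH(OH)Et centre formed is erased in step 12.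

**Step 12**
Reactants: 21 oxolane triol
Product: 22 (3R)-3-hydroxy-3-{(2R,5S)-5-methyl-2-propanoyl-5-[(4R,8R)-4,8,12-trimethyltridecyl]oxolan-2-yl}pent-4-yn-2-one
Conditions: Dess–Martin periodinane, CH2Cl2, 0 °C to rt
Reagents that add atoms: none
Why: Dess–Martin oxidation turns both secondary alcohols into ketones (propanoyl and acetyl) while the tertiary alcohol cannot react, which unveils the 1,4-diketone and removes the two auxiliary carbinol centres.

**Step 13**
Reactants: 22 hydroxy 1,4-diketone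
Product: 23 triethylsilyl ether of 22
Conditions: TESOTf, 2,6-lutidine, CH2Cl2, −78 to 0 °C
Reagents that add atoms: triethylsilyl trifluoromethanesulfonate, CC[Si](CC)(CC)OS(=O)(=O)C(F)(F)F
Why: Silylation of the tertiary α-hydroxy ketone blocks base-induced retro-aldol cleavage of the β-hydroxy ketone unit, which would destroy both quaternary centres in the next step.

**Step 14**
Reactants: 23 triethylsilyl ether of 22
Product: 25 (2S,5R,9S)-9-ethynyl-2,7,8-trimethyl-9-[(triethylsilyl)oxy]-2-[(4R,8R)-4,8,12-trimethyltridecyl]-1-oxaspiro[4.4]non-7-en-6-one, via aldol adduct 24 (not isolated)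
Conditions: t-BuOK (0.5 equiv), t-BuOH/THF, 0 °C to rt
Reagents that add atoms: none
Why: Key intramolecular aldol condensation of the 1,4-diketone (as in jasmone syntheses): the enolate of the ethyl ketone adds 5-exo-trig to the methyl ketone, helped by the two quaternary carbons, and E1cB dehydration gives the tetrasubstituted cyclopentenone without touching the two quaternary stereocentres.

**Step 15**
Reactants: 25 ethynyl silyl ether spiro-enone
Product: 26 alpha-tocospiro A
Conditions: HgSO4 (10 mol %), 1 M H2SO4, THF/H2O, 40 °C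
Reagents that add atoms: water, O
Why: Mercury-catalysed Markovnikov hydration of the terminal alkyne (Kucherov reaction) gives the methyl ketone and the aqueous acid hydrolyses the silyl ether in the same operation, with no stereocentre involved.

**Compound list**
1 | (2E,7R,11R)-3,7,11,15-tetramethylhexadec-2-en-1-ol (natural phytol) | OC/C=C(\C)CCC[C@H](C)CCC[C@H](C)CCCC(C)C | starting material
2 | {(2S,3S)-3-methyl-3-[(4R,8R)-4,8,12-trimethyltridecyl]oxiran-2-yl}methanol | OC[C@@H]1O[C@@]1(C)CCC[C@H](C)CCC[C@H](C)CCCC(C)C | intermediate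
3 | (3S,7R,11R)-3,7,11,15-tetramethylhexadecane-1,3-diol | OCC[C@@](C)(O)CCC[C@H](C)CCC[C@H](C)CCCC(C)C | intermediate
4 | (3S,7R,11R)-1-iodo-3,7,11,15-tetramethylhexadecan-3-ol | ICC[C@@](C)(O)CCC[C@H](C)CCC[C@H](C)CCCC(C)C | intermediate
5 | triethyl{[(3S,7R,11R)-1-iodo-3,7,11,15-tetramethylhexadecan-3-yl]oxy}silane | ICC[C@@](C)(O[Si](CC)(CC)CC)CCC[C@H](C)CCC[C@H](C)CCCC(C)C | intermediate
6 | but-1-yne | CCC#C | starting material
7 | (E)-but-1-enylzirconocene chloride (Cp written as cyclopentadienyl rings on Zr) | CC/C=C/[Zr](Cl)(C1C=CC=C1)C1C=CC=C1 | intermediate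
8 | (E)-1-iodobut-1-ene | CC/C=C/I | intermediate
9 | ethyl (2S)-2-hydroxypropanoate (ethyl (S)-lactate) | C[C@H](O)C(=O)OCC | starting material
10 | (2S)-2-hydroxy-N-methoxy-N-methylpropanamide | C[C@H](O)C(=O)N(C)OC | intermediate
11 | (E)-but-1-enyllithium | CC/C=C/[Li] | intermediate
12 | (2S,4E)-2-hydroxyhept-4-en-3-one | C[C@H](O)C(=O)/C=C/CC | intermediate
13 | (2S)-4,5-dibromo-2-hydroxyheptan-3-one (anti adduct, both C4/C5 pairs) | C[C@H](O)C(=O)C(Br)C(Br)CC | intermediate
14 | (2S,4Z)-4-bromo-2-hydroxyhept-4-en-3-one | C[C@H](O)C(=O)/C(Br)=C/CC | intermediate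
15 | (2S,3S,4Z)-4-bromo-3-ethynylhept-4-ene-2,3-diol | C[C@H](O)[C@@](O)(C#C)/C(Br)=C/CC | intermediate
16 | {(3R,7R,11R)-3,7,11,15-tetramethyl-3-[(triethylsilyl)oxy]hexadecyl}lithium | [Li]CC[C@@](C)(O[Si](CC)(CC)CC)CCC[C@H](C)CCC[C@H](C)CCCC(C)C | intermediate
17 | lithium B-methoxy-B-{(3R,7R,11R)-3,7,11,15-tetramethyl-3-[(triethylsilyl)oxy]hexadecyl}-9-borabicyclo[3.3.1]nonan-9-uide | [Li+].CO[B-]1(CC[C@@](C)(O[Si](CC)(CC)CC)CCC[C@H](C)CCC[C@H](C)CCCC(C)C)C2CCCC1CCC2 | intermediate
18 | (2S,3R,4E)-3-ethynyl-4-{(3S,7R,11R)-3,7,11,15-tetramethyl-3-[(triethylsilyl)oxy]hexadecyl}hept-4-ene-2,3-diol | C[C@H](O)[C@@](O)(C#C)/C(CC[C@@](C)(O[Si](CC)(CC)CC)CCC[C@H](C)CCC[C@H](C)CCCC(C)C)=C/CC | intermediate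
19 | (2S,3S)-3-[(2R,3S)-3-ethyl-2-{(3S,7R,11R)-3,7,11,15-tetramethyl-3-[(triethylsilyl)oxy]hexadecyl}oxiran-2-yl]pent-4-yne-2,3-diol | C[C@H](O)[C@@](O)(C#C)[C@]1(CC[C@@](C)(O[Si](CC)(CC)CC)CCC[C@H](C)CCC[C@H](C)CCCC(C)C)O[C@H]1CC | intermediate
20 | (2S,3S)-3-{(2R,3S)-3-ethyl-2-[(3S,7R,11R)-3-hydroxy-3,7,11,15-tetramethylhexadecyl]oxiran-2-yl}pent-4-yne-2,3-diol | C[C@H](O)[C@@](O)(C#C)[C@]1(CC[C@@](C)(O)CCC[C@H](C)CCC[C@H](C)CCCC(C)C)O[C@H]1CC | intermediate
21 | (2S,3S)-3-{(2S,5S)-2-[(1S)-1-hydroxypropyl]-5-methyl-5-[(4R,8R)-4,8,12-trimethyltridecyl]oxolan-2-yl}pent-4-yne-2,3-diol | C[C@H](O)[C@@](O)(C#C)[C@]1(CC[C@](C)(CCC[C@H](C)CCC[C@H](C)CCCC(C)C)O1)[C@@H](O)CC | intermediate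
22 | (3R)-3-hydroxy-3-{(2R,5S)-5-methyl-2-propanoyl-5-[(4R,8R)-4,8,12-trimethyltridecyl]oxolan-2-yl}pent-4-yn-2-one | CC(=O)[C@@](O)(C#C)[C@]1(CC[C@](C)(CCC[C@H](C)CCC[C@H](C)CCCC(C)C)O1)C(=O)CC | intermediate
23 | (3R)-3-{(2R,5S)-5-methyl-2-propanoyl-5-[(4R,8R)-4,8,12-trimethyltridecyl]oxolan-2-yl}-3-[(triethylsilyl)oxy]pent-4-yn-2-one | CC(=O)[C@@](O[Si](CC)(CC)CC)(C#C)[C@]1(CC[C@](C)(CCC[C@H](C)CCC[C@H](C)CCCC(C)C)O1)C(=O)CC | intermediate
24 | 9-ethynyl-8-hydroxy-2,7,8-trimethyl-9-[(triethylsilyl)oxy]-2-[(4R,8R)-4,8,12-trimethyltridecyl]-1-oxaspiro[4.4]nonan-6-one (C2, C5, C9 as in 25; C7 and C8 undefined) | C#C[C@]1(O[Si](CC)(CC)CC)C(C)(O)C(C)C(=O)[C@@]12CC[C@](C)(CCC[C@H](C)CCC[C@H](C)CCCC(C)C)O2 | intermediate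
25 | (2S,5R,9S)-9-ethynyl-2,7,8-trimethyl-9-[(triethylsilyl)oxy]-2-[(4R,8R)-4,8,12-trimethyltridecyl]-1-oxaspiro[4.4]non-7-en-6-one | C#C[C@]1(O[Si](CC)(CC)CC)C(C)=C(C)C(=O)[C@@]12CC[C@](C)(CCC[C@H](C)CCC[C@H](C)CCCC(C)C)O2 | intermediate
26 | (2S,5R,9S)-9-acetyl-9-hydroxy-2,7,8-trimethyl-2-[(4R,8R)-4,8,12-trimethyltridecyl]-1-oxaspiro[4.4]non-7-en-6-one (alpha-tocospiro A) | CC(=O)[C@]1(O)C(C)=C(C)C(=O)[C@@]12CC[C@](C)(CCC[C@H](C)CCC[C@H](C)CCCC(C)C)O2 | target

**Totals**
Total step count: 15. Longest linear sequence: 10 steps (steps 1–4 then 10–15; the lactate branch 6–9 then 10–15 and the butyne branch 5, 7–9 then 10–15 are equally long).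

**Three steps most likely to fail**

Step 10. The vinyl bromide 15 is hindered and carries two free hydroxyls and a free alkyne, so the cross-coupling may be slow or the alkyne may interfere. The fallback sets out from 10 (using 6 and 5) and comes back at 18. But-1-yne 6 and EtMgBr give but-1-ynylmagnesium bromide F1, which converts 10 into (2S)-2-hydroxyhept-4-yn-3-one F2. Chelate-controlled addition of HC≡CMgBr, in the same sense as step 9, gives (2S,3R)-3-ethynylhept-4-yne-2,3-diol F3. Iodide 5 and Mg turnings give {(3S,7R,11R)-3,7,11,15-tetramethyl-3-[(triethylsilyl)oxy]hexadecyl}magnesium iodide F4. F3 is first deprotonated three times with EtMgBr (both hydroxyls and the terminal alkyne, which is thereby masked as its acetylide), then F4 and CuI (10 mol %) are added in Et2O/THF at reflux. Hydroxyl-directed anti-carbomagnesiation of the internal alkyne puts the alkyl group on the carbon next to the tertiary alkoxide, and protonation gives the same (E)-alkene 18.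

Step 11. The dioxirane may react slowly or unselectively at the crowded alkene, and the acid stage can divert into a semipinacol shift of the α-hydroxy epoxide or a 6-endo opening. The fallback sets out from 18 and comes back at 21. Bu4NF removes the silyl group to give (2S,3R,4E)-3-ethynyl-4-[(3S,7R,11R)-3-hydroxy-3,7,11,15-tetramethylhexadecyl]hept-4-ene-2,3-diol F5. VO(acac)2/t-BuOOH in CH2Cl2 then epoxidises under direction of the allylic tertiary hydroxyl (substrate control in place of reagent control). In the preferred transition state the slim ethynyl group takes the in-plane position that suffers A(1,2) strain and the hydroxyethyl group points away, so oxygen enters on the same face and gives epoxide 20. Addition of CSA closes 20 to 21.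

Step 14. The methyl ketone can enolise and attack the propanoyl group instead (giving the isomeric 3-ethylcyclopentenone), and loss of the silyl group under base would open the way to retro-aldol scrambling. The fallback sets out from 23 and comes back at 25 through 24. IBX in DMSO/toluene at 70 °C dehydrogenates only the ethyl ketone (the acetyl group has no β-hydrogen) to the vinyl ketone (3R)-3-{(2R,5S)-5-methyl-2-(prop-2-enoyl)-5-[(4R,8R)-4,8,12-trimethyltridecyl]oxolan-2-yl}-3-[(triethylsilyl)oxy]pent-4-yn-2-one F6. Conjugate reduction with [(Ph3P)CuH]6 in toluene generates the copper enolate regiospecifically at the propanoyl α-carbon, and this closes onto the acetyl carbonyl (reductive intramolecular aldol) to give 24. Dehydration of 24 with t-BuOK gives 25.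

**Further compounds**
F1 | step 10 | but-1-ynylmagnesium bromide | CCC#C[Mg]Br
F2 | step 10 | (2S)-2-hydroxyhept-4-yn-3-one | C[C@H](O)C(=O)C#CCC
F3 | step 10 | (2S,3R)-3-ethynylhept-4-yne-2,3-diol | C[C@H](O)[C@@](O)(C#C)C#CCC
F4 | step 10 | {(3S,7R,11R)-3,7,11,15-tetramethyl-3-[(triethylsilyl)oxy]hexadecyl}magnesium iodide | I[Mg]CC[C@@](C)(O[Si](CC)(CC)CC)CCC[C@H](C)CCC[C@H](C)CCCC(C)C
F5 | step 11 | (2S,3R,4E)-3-ethynyl-4-[(3S,7R,11R)-3-hydroxy-3,7,11,15-tetramethylhexadecyl]hept-4-ene-2,3-diol | C[C@H](O)[C@@](O)(C#C)/C(CC[C@@](C)(O)CCC[C@H](C)CCC[C@H](C)CCCC(C)C)=C/CC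
F6 | step 14 | (3R)-3-{(2R,5S)-5-methyl-2-(prop-2-enoyl)-5-[(4R,8R)-4,8,12-trimethyltridecyl]oxolan-2-yl}-3-[(triethylsilyl)oxy]pent-4-yn-2-one | CC(=O)[C@@](O[Si](CC)(CC)CC)(C#C)[C@]1(CC[C@](C)(CCC[C@H](C)CCC[C@H](C)CCCC(C)C)O1)C(=O)C=C
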